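**Assumption:** the target is natural (2R,3′E,7′E)-α-tocotrienol. Commercial (S)-Trolox and (E)-geranylacetone are available; geranylacetone is sold as E/Z mixtures, so the E isomer is purified or bought as such.

## Retrosynthesis
- The target is the free phenol, so the last step removes a MOM group from the phenol.
- The C2′–C3′ bond is made by a B-alkyl Suzuki coupling between an alkyl-9-BBN and an (E)-vinyl iodide.
- The alkyl-9-BBN comes from hydroboration of a 2-vinylchromane. The vinylchromane is made from (S)-Trolox by ester → aldehyde → Wittig methylenation.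
- The vinyl iodide comes from geranylacetone: ketone → terminal alkyne → Zr-catalysed carboalumination/iodination. This sets the E-trisubstituted alkene and carries the two prenyl-type alkenes through unchanged.
- No ring is formed. The chromane ring and the only stereocentre (C2) come from (S)-Trolox. The (S)→(R) descriptor change is only a CIP priority swap (chain CH₂ replaces the C1′ group), not an inversion.

## Route

**Step 1**
Reactants: 1, (S)-Trolox
Product: 2, methyl (2S)-6-hydroxy-2,5,7,8-tetramethylchromane-2-carboxylate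
Conditions: TMSCHN₂, MeOH/PhMe (1:3), 0 °C → rt, 1 h
Reagents that add atoms: trimethylsilyldiazomethane, C[Si](C)(C)C=[N+]=[N-] (adds CH₃)
Why: Mild esterification of the carboxylic acid. The quaternary C2 has no α-H and is untouched.

**Step 2**
Reactants: 2
Product: 3, methyl (2S)-6-(methoxymethoxy)-2,5,7,8-tetramethylchromane-2-carboxylate
Conditions: NaH, THF/DMF, 0 °C; then MOMCl, 0 °C → rt
Reagents that add atoms: chloromethyl methyl ether, COCCl (adds CH₂OCH₃)
Why: Williamson-type acetal formation on the phenol. MOM survives DIBAL, ylides, 9-BBN and Suzuki base, and is removed by acid at the end. Hydrogenolysable groups such as benzyl are avoided because they would need H₂/Pd, which would reduce the trienes.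

**Step 3**
Reactants: 3
Product: 4, (2S)-6-(methoxymethoxy)-2,5,7,8-tetramethylchromane-2-carbaldehyde
Conditions: DIBAL-H (1.2 equiv), toluene, −78 °C, 1 h; Rochelle salt work-up
Reagents that add atoms: none
Why: Partial ester reduction at −78 °C. The hindered α-quaternary ester stops at the aldehyde, which cannot epimerise because C2 has no α-H.

**Step 4**
Reactants: 4
Product: 5, (2S)-6-(methoxymethoxy)-2,5,7,8-tetramethyl-2-vinylchromane
Conditions: Ph₃P⁺CH₃ Br⁻, KOtBu, THF, 0 °C → rt
Reagents that add atoms: methyltriphenylphosphonium bromide, C[P+](c1ccccc1)(c1ccccc1)c1ccccc1.[Br-] (adds =CH₂)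
Why: Wittig methylenation makes a terminal alkene with no new stereocentre. C2 is not involved.

**Step 5**
Reactants: 6, (E)-geranylacetone
Product: 7, (E)-6,10-dimethylundeca-5,9-dien-1-yne
Conditions: (i) LDA (1.1 equiv), THF, −78 °C; ClP(O)(OEt)₂ (1.2 equiv), −78 → 0 °C; (ii) LDA (2.5 equiv), −78 °C → rt
Reagents that add atoms: none (diethyl chlorophosphate, CCOP(=O)(Cl)OCC, is lost as phosphate)
Why: Kinetic deprotonation at the methyl group gives the terminal enol phosphate, and excess LDA eliminates it to the terminal alkyne (ketone-to-alkyne one-pot method). The trisubstituted alkenes are unaffected.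

**Step 6**
Reactants: 7
Product: 8, (1E,5E)-1-iodo-2,6,10-trimethylundeca-1,5,9-triene
Conditions: Me₃Al (2 equiv), Cp₂ZrCl₂ (0.2 equiv), ClCH₂CH₂Cl, 0 °C → rt, 8 h; evaporate volatiles; I₂ (1.5 equiv), THF, −30 → 0 °C
Reagents that add atoms: trimethylaluminium, C[Al](C)C (adds CH₃); iodine, II (adds I)
Why: Negishi Zr-catalysed carboalumination is a syn methylalumination that puts Me on the internal alkyne carbon and Al on the terminal one. Iodinolysis with retention gives the E-trisubstituted vinyl iodide, which corresponds to the C3′=C4′ alkene of the target.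

**Step 7**
Reactants: 5
Product: 9, 9-[2-((2R)-6-(methoxymethoxy)-2,5,7,8-tetramethylchroman-2-yl)ethyl]-9-BBN
Conditions: 9-BBN-H (1.1 equiv), THF, 0 °C → rt, 3 h
Reagents that add atoms: 9-borabicyclo[3.3.1]nonane, C1CC2CCCC(C1)B2 (adds the alkyl-B unit)
Why: Anti-Markovnikov syn-hydroboration puts boron on the terminal carbon. Boron is then γ to the ring oxygen, so no β-alkoxide elimination can open the chromane; a chromanylmethyl metal would do exactly that. C2 is unchanged and is now named (R) only because of the priority swap.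

**Step 8**
Reactants: 9 and 8
Product: 10, MOM-protected (2R,3′E,7′E)-α-tocotrienol
Conditions: PdCl₂(dppf)·CH₂Cl₂ (5 mol %), 3 M aq K₃PO₄, THF, 25 °C → 45 °C, 12 h
Reagents that add atoms: none
Why: B-alkyl Suzuki–Miyaura coupling forms the sp³–sp² C2′–C3′ bond with retention of alkene geometry. No stereocentre is created, and the prenyl-type alkenes do not react.

**Step 9**
Reactants: 10
Product: 11, (2R,3′E,7′E)-α-tocotrienol
Conditions: 2 M HCl, THF/MeOH (1:1), 40 °C, 4 h, under Ar, in the dark
Reagents that add atoms: none
Why: Acid hydrolysis of the aryl MOM acetal. These conditions are milder than the hot HCl/ZnCl₂ used to make chromanols industrially, so C2 and the trienes are not scrambled.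

## Compound list
1 | (S)-Trolox, (2S)-6-hydroxy-2,5,7,8-tetramethylchromane-2-carboxylic acid | OC(=O)[C@]1(C)CCc2c(C)c(O)c(C)c(C)c2O1 | starting material
2 | methyl (2S)-6-hydroxy-2,5,7,8-tetramethylchromane-2-carboxylate | COC(=O)[C@]1(C)CCc2c(C)c(O)c(C)c(C)c2O1 | intermediate
3 | methyl (2S)-6-(MOM-oxy)-2,5,7,8-tetramethylchromane-2-carboxylate | COC(=O)[C@]1(C)CCc2c(C)c(OCOC)c(C)c(C)c2O1 | intermediate
4 | (2S)-6-(MOM-oxy)-2,5,7,8-tetramethylchromane-2-carbaldehyde | O=C[C@]1(C)CCc2c(C)c(OCOC)c(C)c(C)c2O1 | intermediate
5 | (2S)-6-(MOM-oxy)-2,5,7,8-tetramethyl-2-vinylchromane | C=C[C@]1(C)CCc2c(C)c(OCOC)c(C)c(C)c2O1 | intermediate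
6 | (E)-geranylacetone, (E)-6,10-dimethylundeca-5,9-dien-2-one | CC(=O)CC/C=C(\C)CCC=C(C)C | starting material
7 | (E)-6,10-dimethylundeca-5,9-dien-1-yne | C#CCC/C=C(\C)CCC=C(C)C | intermediate
8 | (1E,5E)-1-iodo-2,6,10-trimethylundeca-1,5,9-triene | CC(C)=CCC/C(C)=C/CC/C(C)=C/I | intermediate
9 | 9-[2-((2R)-6-(MOM-oxy)-2,5,7,8-tetramethylchroman-2-yl)ethyl]-9-BBN | C1CC2CCCC(C1)B2CC[C@]3(C)CCc4c(C)c(OCOC)c(C)c(C)c4O3 | intermediate
10 | MOM ether of (2R,3′E,7′E)-α-tocotrienol | CC(C)=CCC/C(C)=C/CC/C(C)=C/CC[C@]1(C)CCc2c(C)c(OCOC)c(C)c(C)c2O1 | intermediate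
11 | (2R,3′E,7′E)-α-tocotrienol | CC(C)=CCC/C(C)=C/CC/C(C)=C/CC[C@]1(C)CCc2c(C)c(O)c(C)c(C)c2O1 | target

## Totals
Total steps: 9. Longest linear sequence: 7 (1 → 2 → 3 → 4 → 5 → 9 → 10 → 11, i.e. steps 1, 2, 3, 4, 7, 8, 9). The vinyl-iodide arm (steps 5–6) is a convergent two-step branch.

## Three steps most likely to fail
1. **Step 8 (Suzuki).** A hindered alkyl-9-BBN with a trisubstituted vinyl iodide can give protodeboronation or slow coupling.
   - Fallback: change the coupling partner. Hydroborate 5 and oxidise to the alcohol, convert it to the iodide, make the alkylzinc, and do a Negishi coupling with 8.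
2. **Step 5 (ketone to terminal alkyne).** Enolisation at the methylene side gives an internal alkyne and loses yield.
   - Fallback: drop the alkyne and vinyl iodide (steps 5–8). Wittig aldehyde 4 with the ylide of commercial (E,E)-farnesyl bromide, then chemoselectively reduce the 1,2-disubstituted C1′=C2′ alkene (diimide).
3. **Step 9 (MOM removal).** Acid may isomerise or hydrate the trienes, or erode C2 by ionisation of the tertiary aryl ether.
   - Fallback: use a TBS phenol ether from Step 2 onwards and remove it with TBAF in THF, a fluoride route with no acid.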